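Chains start slowly.

in all of them: free monomer 0.25 M

| flask | initiator | remark | time |
|---|---|---|---|
| blue | 6.7 mol% | run made earlier |  |
| teal | 15 mol% | run made earlier |  |
| flask | 10 mol% |  | 1.0 h |

- blue (time / min: monomer in chains / %, free monomer / %): 3.00: 0.5, 98.9; 10.0: 5.8, 93.2; 15.0: 12.6, 87.5; 25.0: 24.0, 79.5; 40.0: 33.2, 65.9
- teal (time / min: monomer in chains / %, free monomer / %): 3.00: 4.7, 96.4; 5.00: 5.5, 93.4; 10.0: 13.5, 85.5; 20.0: 31.4, 68.4; 40.0: 49.6, 51.7

(scatter of a reading: 1 percentage point)

- the average divides the monomer in chains by the number of chains begun, living and dead together
- what was read earlier has a scatter of 1 percentage point, one standard deviation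
- the earlier runs do not show the number of chains; that part of a forecast is a guess

1. whether the average number of monomer units in a chain (chains begun, living or dead) reaches 5.0 by 1.0 h (no / yes)
2. average number of monomer units in a chain (chains begun, living or dead) at 1.0 h

1. First instants. At 3.00 min the blue run holds 0.5% monomer in chains and the teal run 4.7%, against a scatter of 1 percentage point. At 10.0 min the teal run, with its larger loading, holds more than the blue run, 13.5% against 5.8%.

2. Middle. At 40.0 min free monomer and monomer in chains sum to 99.1% in the blue run and 101% in the teal run. So monomer leaving the free pool is read as monomer in chains. The last intervals give first-order slopes of 0.0125 min⁻¹ (blue) and 0.0140 min⁻¹ (teal). Their mean, 0.0133 min⁻¹, is frozen as a pseudo-first-order slope.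

3. End. The flask's loading is the geometric mean of the two, 10.0%. So the mean of the two readings at 40.0 min, 58.8% free monomer, stands in for the flask. The frozen slope carries it to 45.1% at 1.0 h, which leaves 54.9% monomer in chains by this reckoning.

4. Rule. Each chain begun is taken to use one initiator, so chains begun stop at the charge. Monomer in chains divided by the loading is then the loading floor, 5.49, a lower limit on the average at that monomer in chains. This value is an estimate, since 54.9% is extrapolated. The floor reaches 5.0 at 50.0% monomer in chains, and the reckoning stands 4.9 points above that. So this reckoning answers yes, with an estimated floor of 5.49.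

5. The forecast says yes, with 5.5: “The lag suggests initiation is slow and perhaps incomplete”. The two differ: its floor is 4.8, and the floor estimated here is 5.49.

    free monomer + initiator → living end + monomer in chains (k = 0.150 L mol⁻¹ min⁻¹)
    free monomer + living end → monomer in chains + living end, rate k2*[living end]*[free monomer] (k = 2.10 L mol⁻¹ min⁻¹)
    2 living end → dead end (k = 5.20 L mol⁻¹ min⁻¹)

The flask gives yes, with an average of 6.50 at 1.0 h. At that time 21% of the initiator is still there. Monomer in chains stands at 51.5%, so the loading floor is 5.15, and the average lies above it. In the same flask stopped at 0.500 h, monomer in chains is 33.3% and the floor is 3.33, less than 5.0. There 39.1% of the initiator is still there, and the average is 5.47.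

The numbers in the tables are calculated with constants of no real substance; noise was put on by code.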